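(The data are calculated on assumed constants, and the scatter is random.)

After 0.250 h the north run has lost more substrate than the west run, and that difference is where I begin.

| flask | substrate | coupling partner | remark | time |
|---|---|---|---|---|
| south-west | 8 mM | 1.3 equiv | run made earlier |  |
| west | 12 mM | 1.3 equiv | run made earlier |  |
| north | 16 mM | 2 equiv | run made earlier |  |
| flask | 16 mM | 1.30 equiv |  | 4.0 h |

| run | time / h | single product / % | bis adduct / % | substrate / % |
|---|---|---|---|---|
| south-west | 0.250 | 6.6 | 1.7 | 94.7 |
| south-west | 0.500 | 13.1 | 1.8 | 88.6 |
| south-west | 0.833 | 19.9 | 0 | 82.4 |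
| south-west | 1.50 | 27.2 | 0 | 70.5 |
| south-west | 3.00 | 43.9 | 1.2 | 54.3 |
| west | 0.250 | 10.8 | 0 | 91.0 |
| west | 0.833 | 24.4 | 0.2 | 74.7 |
| west | 1.33 | 33.6 | 0 | 62.8 |
| west | 2.50 | 49.5 | 0.8 | 45.3 |
| west | 3.00 | 53.3 | 2.6 | 42.0 |
| north | 0.250 | 17.3 | 0 | 82.3 |
| north | 0.833 | 43.4 | 1.0 | 54.8 |
| north | 1.33 | 53.5 | 3.0 | 42.3 |
| north | 2.50 | 68.6 | 3.8 | 24.1 |
| north | 3.00 | 67.9 | 4.7 | 19.1 |

(scatter of a reading: 1 percentage point)

- amount of single product in percent of the substrate charged, at 25 min, 80 min and 4.0 h



Substrate's pseudo-first-order constant, ln(charged/left) over time, is 0.779 h⁻¹ in the north run and 0.377 h⁻¹ in the west run. That is twice, and [coupling partner] as charged is also twice. So I write the rate as k[substrate][coupling partner].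

But one early reading carries a scatter of 1 percentage point on a loss of 9.00%, and [coupling partner] sinks as the run goes. So I turn to late readings and integrate, assuming that each substrate lost takes one coupling partner:

k = ln( ([coupling partner]/[substrate]) ÷ (the same ratio as charged) ) ÷ ( ([coupling partner] − [substrate]) · t )

At 3.00 h the south-west run gives 0.0247 mM⁻¹ h⁻¹ and the west run 0.0256 mM⁻¹ h⁻¹. I carry their mean, the second-order constant k = 0.0251 mM⁻¹ h⁻¹.

Yet those runs share one ratio of equivalents, so on their own they do not separate the partner from the substrate. The north run can: k gives it 22.4% substrate at 2.50 h, against 24.1% read, near enough to keep k.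

But substrate lost and single product are different counts. The north run's share of single product in substrate lost is 97.7% at 0.250 h, 96.0% at 0.833 h, and 87.2% over its last two readings. That run holds more partner, but if the later steps are first order in it too, the partner cancels from the share at a given loss of substrate, and these north readings stand at losses of 17.7%, 45.2% and, on average, 78.4%. For the flask I reckon:

25 min: 18.3% converted, so 17.8% single product
80 min: 43.1% converted, so 41.3% single product
4.0 h: 72.9% converted, so 63.5% single product

The forecast reads 17.3%, 40% and 65%, on the ground “That scales with the partner, so the reaction is first order in each”. Its last value lies 1.5 points above mine.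

The flask gives 18.2%, 41.3% and 64.1%.

    substrate + coupling partner → single product + released group (k = 0.425 M⁻¹ min⁻¹)
    coupling partner + single product → bis adduct + released group (k = 0.0610 M⁻¹ min⁻¹)
    coupling partner + bis adduct → over-reaction product (k = 1.02 M⁻¹ min⁻¹)

At 4.00 h the flask holds 36% of its coupling partner, so the substrate's half-life by the first step alone, ln(2)/(k[coupling partner]), has grown from 1.33 h as charged to 3.65 h. At that time the flask still makes single product 3.12 times faster than it uses it up, each step taken net. Part of what holds the flask's single product at 64.1% is the wearing away of coupling partner together with the reading at this time: without that wearing away the flask gives 72.1%, and left to 40.0 h it reaches 71.8%.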